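**Retrosynthetic overview**
- The target is opened at two C–O bonds at once, the C3–O ester bond and the O1–C2 ring bond. Both come from an oxidative anti oxy-acyloxylation of an (E)-aryl diene with the side-chain acid. The dihydrofuran ring is the only ring formed, and it is formed in the last step.
- The aryl diene, 5-[(1E)-3-methylbuta-1,3-dienyl]-2,4-dihydroxyacetophenone, comes from 5-iodo-2,4-dihydroxyacetophenone and an (E)-dienylboronate (from 2-methylbut-1-en-3-yne and pinacolborane). The iodide comes from 2,4-dihydroxyacetophenone.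
- The acid, (2Z)-2-(acetoxymethyl)but-2-enoic acid, comes from tert-butyl but-2-ynoate by syn-hydroalumination, hydroxymethylation and acetylation, then tert-butyl cleavage.

Assumption: the sense of induction of the new step 5 cannot be predicted with certainty; it is written with (S)-tBu-Quinox as the ligand giving (2R), and the equally available (R)-ligand is used if the sense proves opposite.

**Route**

Step 1
Reactants: 1 2,4-dihydroxyacetophenone
Product: 2 1-(2,4-dihydroxy-5-iodophenyl)ethan-1-one
Conditions: ICl (1.05 equiv), AcOH, 20 °C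
Reagents that add atoms: iodine monochloride, ClI
Why: Electrophilic aromatic iodination goes to C5, which is para to the chelated 2-OH, ortho to the 4-OH and less hindered than C3 between the two oxygens (the selectivity expected by analogy with ICl/AcOH on 2,4-dihydroxybenzaldehyde), and the product is crystallised free of any 3-iodo isomer.

Step 2
Reactants: 2 1-(2,4-dihydroxy-5-iodophenyl)ethan-1-one; 3 2-methylbut-1-en-3-yne; 4 pinacolborane
Product: 6 1-{2,4-dihydroxy-5-[(1E)-3-methylbuta-1,3-dien-1-yl]phenyl}ethan-1-one, via dienyl pinacolboronate 5 (not isolated)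
Conditions: 3, 4, Cp2ZrHCl (5 mol%), Et3N (10 mol%), CH2Cl2, 25 °C; evaporate; then 2, Pd(dppf)Cl2 (3 mol%), K3PO4 (4 equiv), THF/H2O 4:1, 45 °C
Reagents that add atoms: none
Why: Zirconocene-catalysed syn-hydroboration of the terminal alkyne gives the (E)-dienylboronate, and Suzuki–Miyaura coupling of the aryl iodide proceeds with retention of alkene geometry at a temperature low enough that the base-sensitive ortho-hydroxyaryl diene does not isomerise to a chromene.

Step 3
Reactants: 7 tert-butyl but-2-ynoate; 8 diisobutylaluminium hydride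
Product: 11 tert-butyl (2Z)-2-[(acetyloxy)methyl]but-2-enoate, via alpha-alumino enoate 9 (not isolated), via aluminium alkoxide 10 (not isolated)
Conditions: iBu2AlH, NMO, THF, 0 °C; CH2O (gas from cracked paraformaldehyde), −20 to 0 °C; then Ac2O, pyridine, DMAP (cat.), 0 to 20 °C
Reagents that add atoms: formaldehyde, C=O; acetic anhydride, CC(=O)OC(C)=O
Why: Conjugate syn-hydroalumination of the ynoate (vinylalumination, a reductive aldol process) places aluminium at the alpha carbon cis to the new beta hydrogen, hydroxymethylation then occurs with retention so that the methyl group ends cis to the ester (Z), and the aluminium alkoxide is acetylated in the flask as in a reductive acetylation.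

Step 4
Reactants: 11 tert-butyl (2Z)-2-[(acetyloxy)methyl]but-2-enoate
Product: 12 (2Z)-2-[(acetyloxy)methyl]but-2-enoic acid
Conditions: CF3CO2H/CH2Cl2 1:4, 0 to 20 °C
Reagents that add atoms: none
Why: Acidolysis of the tert-butyl ester (E1 loss of isobutene) leaves the primary acetate and the Z-trisubstituted alkene untouched.

Step 5
Reactants: 6 1-{2,4-dihydroxy-5-[(1E)-3-methylbuta-1,3-dien-1-yl]phenyl}ethan-1-one; 12 (2Z)-2-[(acetyloxy)methyl]but-2-enoic acid
Product: 14 (2R,3S)-5-acetyl-6-hydroxy-2-(prop-1-en-2-yl)-2,3-dihydro-1-benzofuran-3-yl (2Z)-2-[(acetyloxy)methyl]but-2-enoate, via para-quinone methide 13 (not isolated)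
Conditions: 12 (3 equiv), Pd(OCOCF3)2 (5 mol%), (S)-tBu-Quinox [(S)-4-tert-butyl-2-(quinolin-2-yl)-4,5-dihydrooxazole] (7.5 mol%), O2 (1 atm), 3 Å MS, toluene, 0 to 20 °C
Reagents that add atoms: none
Why: Proposed new method: a chloride-free divalent palladium–Quinox phenoxide formed at the more acidic 4-OH should insert the neighbouring styrenyl C=C in a 5-endo syn-oxypalladation that closes the dihydrofuran ring and sets C2 under ligand control; the resulting C3-benzylpalladium has no syn beta-hydrogen (palladium is cis to the isopropenyl group) and is activated by the ortho ring oxygen and the para 6-OH, so it loses zerovalent palladium (reoxidised by O2) to give quinone methide 13, to which acid 12 adds 1,6 at C3 anti to the isopropenyl group, giving the 2,3-trans ester; the closest known reaction type is the palladium-catalysed enantioselective difunctionalisation of ortho-vinylphenols through quinone methide intermediates (Wacker-type nucleopalladation, then nucleophile capture), together with Hegedus-type 5-endo heteropalladation.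

**Compound list**

1 | 1-(2,4-dihydroxyphenyl)ethan-1-one (2,4-dihydroxyacetophenone) | CC(=O)c1ccc(O)cc1O | starting material
2 | 1-(2,4-dihydroxy-5-iodophenyl)ethan-1-one | CC(=O)c1cc(I)c(O)cc1O | intermediate
3 | 2-methylbut-1-en-3-yne | C=C(C)C#C | starting material
4 | pinacolborane (4,4,5,5-tetramethyl-1,3,2-dioxaborolane) | [H]B1OC(C)(C)C(C)(C)O1 | starting material
5 | 4,4,5,5-tetramethyl-2-[(1E)-3-methylbuta-1,3-dien-1-yl]-1,3,2-dioxaborolane (not isolated) | C=C(C)/C=C/B1OC(C)(C)C(C)(C)O1 | intermediate
6 | 1-{2,4-dihydroxy-5-[(1E)-3-methylbuta-1,3-dien-1-yl]phenyl}ethan-1-one | C=C(C)/C=C/c1cc(C(C)=O)c(O)cc1O | intermediate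
7 | tert-butyl but-2-ynoate | CC#CC(=O)OC(C)(C)C | starting material
8 | diisobutylaluminium hydride | CC(C)C[AlH]CC(C)C | starting material
9 | tert-butyl (2E)-2-[bis(2-methylpropyl)alumanyl]but-2-enoate (not isolated; methyl cis to the ester) | C/C=C(\C(=O)OC(C)(C)C)[Al](CC(C)C)CC(C)C | intermediate
10 | tert-butyl (2Z)-2-({[bis(2-methylpropyl)alumanyl]oxy}methyl)but-2-enoate (not isolated) | C/C=C(\C(=O)OC(C)(C)C)CO[Al](CC(C)C)CC(C)C | intermediate
11 | tert-butyl (2Z)-2-[(acetyloxy)methyl]but-2-enoate | C/C=C(\C(=O)OC(C)(C)C)COC(C)=O | intermediate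
12 | (2Z)-2-[(acetyloxy)methyl]but-2-enoic acid | C/C=C(\C(=O)O)COC(C)=O | intermediate
13 | (2S)-5-acetyl-2-(prop-1-en-2-yl)-1-benzofuran-6(2H)-one, the para-quinone methide (not isolated; same spatial arrangement at C2 as in 14) | C=C(C)[C@H]1OC2=CC(=O)C(C(C)=O)=CC2=C1 | intermediate
14 | (2R,3S)-5-acetyl-6-hydroxy-2-(prop-1-en-2-yl)-2,3-dihydro-1-benzofuran-3-yl (2Z)-2-[(acetyloxy)methyl]but-2-enoate (2,3-trans) | C=C(C)[C@H]1Oc2cc(O)c(C(C)=O)cc2[C@@H]1OC(=O)/C(=C\C)COC(C)=O | target

**Totals and risks**

Total step count: 5. Longest linear sequence: 3 steps (1 → 2 → 6 → 14; the acid branch 7 → 11 → 12 → 14 is equally long).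

The three steps most likely to fail:

Step 5 (the new reaction). The main risks are:
- quinone methide 13 tautomerising to the aromatic benzofuran instead of being captured by the acid;
- a competing 1,4-oxidation of the diene through a pi-allyl palladium species, giving a chromene;
- insufficient enantio- or diastereoselectivity.

The fallback uses known chemistry, sets out from 6 and comes back to the route at 14. Compound 6 is silylated (TBSCl, imidazole, DMAP, DMF, 40 °C) to 1-{2,4-bis[(tert-butyldimethylsilyl)oxy]-5-[(1E)-3-methylbuta-1,3-dien-1-yl]phenyl}ethan-1-one F1. Shi asymmetric epoxidation with the enantiomer of the usual D-fructose-derived ketone (made from L-sorbose; KHSO5, K2CO3 buffer at pH 10.5, MeCN/dimethoxymethane/H2O, 0 °C) attacks the trans-disubstituted styrenyl alkene in preference to the 1,1-disubstituted one and gives 1-{2,4-bis[(tert-butyldimethylsilyl)oxy]-5-[(2S,3S)-3-(prop-1-en-2-yl)oxiran-2-yl]phenyl}ethan-1-one F2. Bu4NF in THF at 0 °C removes both silyl groups, and the freed 4-phenoxide opens the epoxide at the allylic carbon with inversion, closing the five-membered ring to the 2,3-trans alcohol 1-[(2R,3S)-3,6-dihydroxy-2-(prop-1-en-2-yl)-2,3-dihydro-1-benzofuran-5-yl]ethan-1-one F3. Yamaguchi esterification of the secondary hydroxyl of F3 with 12 (2,4,6-trichlorobenzoyl chloride, Et3N, then F3 and catalytic DMAP, toluene, 20 °C) gives 14; the chelated 6-OH is not acylated and the mixed-anhydride protocol avoids Z to E isomerisation.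

Step 3. The risks are competing 1,2-reduction of the ester, poor capture of gaseous formaldehyde, and erosion of the Z geometry.

The fallback sets out from 7 and comes back at 11. Syn-hydrostannation of 7 catalysed by Pd(PPh3)4 (Bu3SnH, THF, 20 °C) places tin at the alpha carbon and gives tert-butyl (2E)-2-(tributylstannyl)but-2-enoate F4. Iododestannylation with retention (I2, CH2Cl2, 0 °C) gives tert-butyl (2E)-2-iodobut-2-enoate F5. Stille hydroxymethylation with Bu3SnCH2OH (Pd(PPh3)4, dioxane, 80 °C), again with retention, gives tert-butyl (2Z)-2-(hydroxymethyl)but-2-enoate F6. Acetylation (Ac2O, pyridine, DMAP) then gives 11.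

Step 2. The risks are protodeboronation of the dienylboronate and base- or heat-induced cyclisation of the ortho-hydroxyaryl diene to a 2,2-dimethylchromene.

The fallback sets out from 2 and comes back at 6. Compound 2 is acetylated (Ac2O, pyridine, 20 °C) to 4-acetyl-6-iodo-1,3-phenylene diacetate F7. A Mizoroki–Heck reaction with isoprene (Pd(OAc)2, P(o-tol)3, Et3N, MeCN, 80 °C, sealed tube) arylates the unsubstituted vinyl terminus; with the ortho oxygen masked, the pi-allyl intermediate undergoes beta-hydride elimination instead of ring closure and gives 4-acetyl-6-[(1E)-3-methylbuta-1,3-dien-1-yl]-1,3-phenylene diacetate F8. Brief methanolysis (K2CO3, MeOH, 0 °C) gives 6.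

**Further compounds**

F1 | step 5 | 1-{2,4-bis[(tert-butyldimethylsilyl)oxy]-5-[(1E)-3-methylbuta-1,3-dien-1-yl]phenyl}ethan-1-one | C=C(C)/C=C/c1cc(C(C)=O)c(O[Si](C)(C)C(C)(C)C)cc1O[Si](C)(C)C(C)(C)C
F2 | step 5 | 1-{2,4-bis[(tert-butyldimethylsilyl)oxy]-5-[(2S,3S)-3-(prop-1-en-2-yl)oxiran-2-yl]phenyl}ethan-1-one | C=C(C)[C@@H]1O[C@H]1c2cc(C(C)=O)c(O[Si](C)(C)C(C)(C)C)cc2O[Si](C)(C)C(C)(C)C
F3 | step 5 | 1-[(2R,3S)-3,6-dihydroxy-2-(prop-1-en-2-yl)-2,3-dihydro-1-benzofuran-5-yl]ethan-1-one | C=C(C)[C@H]1Oc2cc(O)c(C(C)=O)cc2[C@@H]1O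
F4 | step 3 | tert-butyl (2E)-2-(tributylstannyl)but-2-enoate | C/C=C(\C(=O)OC(C)(C)C)[Sn](CCCC)(CCCC)CCCC
F5 | step 3 | tert-butyl (2E)-2-iodobut-2-enoate | C/C=C(\C(=O)OC(C)(C)C)I
F6 | step 3 | tert-butyl (2Z)-2-(hydroxymethyl)but-2-enoate | C/C=C(\C(=O)OC(C)(C)C)CO
F7 | step 2 | 4-acetyl-6-iodo-1,3-phenylene diacetate | CC(=O)Oc1cc(OC(C)=O)c(C(C)=O)cc1I
F8 | step 2 | 4-acetyl-6-[(1E)-3-methylbuta-1,3-dien-1-yl]-1,3-phenylene diacetate | C=C(C)/C=C/c1cc(C(C)=O)c(OC(C)=O)cc1OC(C)=O
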